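## Structural features

Brandisianin A (21) is an isoflavone: benzene ring A is fused to 4-pyranone ring C, and the tetrasubstituted ring B is attached to C3 of ring C by one C3–C1' bond. Ring A carries free hydroxyls at C5 and C7; with the ring oxygen O1 on C8a they form a 1,3,5-trioxygenated (phloroglucinol) ring whose fourth substituted carbon, C4a, bears the C4 carbonyl. Ring B carries methoxy groups at C2' and C5' and a 3-methylbut-2-enyl (prenyl) ether at C4'. There is no stereocentre; the only stereochemical element on the way is an enol ether geometry that disappears. The fragile groups are the aryl prenyl ether (ionised by strong protic or Lewis acids and by zerovalent palladium when hot, lost on hydrogenation, epoxidised by peracids), C2 of the pyranone (opened by hydroxide or alkoxide, with possible loss of C2 as formate) and the electron-rich ring A. The real difficulty is chemoselectivity: two phenols on ring A must end up free while an acid- and hydrogenolysis-sensitive ether sits on ring B, and the 4'-oxygen is not the most acidic phenol, so late prenylation would not be selective. The key step uses the fact that C8a, C8, C7, C6, C5, C4a and C4 with their oxygens are a folded 3,5,7-triketo ester chain, so the ring A phenols are born free. A carbon at aldehyde oxidation level next to C3 (the future C2) then lets the new C8a oxygen close ring C.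

## Logic of the disconnections

Chain numbering of the open precursor: C1 = future C8a, C6 = C4a, C7 = C4, C8 = C3, C9 = C2.

**21 to 19.** The O1–C2 and C4a–C8a bonds are cut, which opens rings C and A at once and leaves the linear triketo ester 19. The cut is made there because every oxygen of ring A is then a chain carbonyl, so no phenol protecting group is needed and nothing remains to be done after the ring closure. In 19, C9 is held as an E methyl enol ether and not as a saturated acetal, for three reasons:
- C8 then has no acidic hydrogen next to a β-leaving group;
- the C7 carbonyl becomes a vinylogous ester and is a poor acceptor for the unwanted aldol fold;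
- the unit is available in one coupling step.

The demand on the forward step is Claisen-mode folding (C6 onto C1) in preference to aldol folding (C2 onto C7) and to closure of the C5 enol oxygen on C9.

**19 to 17.** The C1–O(methyl) ester bond is traced back to a dioxinone that masks C1–C3. This is done because 19 is too prone to spontaneous cyclisation to be carried or stored. The gain is a stable, chromatographable intermediate. The demand is a neutral unmasking that is followed at once by the key step.

**17 to 12 and 15.** The C6–C7 bond is cut, giving a ring B acyl donor and a six-carbon dioxinone ketone. The cut is convergent and puts all of ring B into one piece. Because 12 has no hydrogen on C8, its activated form cannot be enolised. The demand is C-acylation at the terminal carbanion of the dianion of 15, with attack at the acyl carbon and not at C9.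

**15 to 13 and 14.** The bond between the dioxinone methyl carbon and the acetyl carbon is cut. Both pieces are catalogue chemicals; the demand is γ-selective acylation of the dienolate.

**12 to 11 to 5 and 8.** After a trivial ester hydrolysis, the C8–C1' bond (C3–C1' of the target) is cut between two sp2 carbons. This brings in C7, C8 and C9 with the enol ether already in place and avoids a sequence of arylation, decarboxylation, formylation and acetalisation. The demand is a coupling mild enough for the prenyl ether, with retention of the alkene geometry.

**8 to 6.** The C–I bond is cut; the demand is α-iodination of a β-alkoxyacrylate with defined geometry.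

**5 to 3 and 4, and 3 to 1.** The O–CH2 bond of the prenyl ether is cut, then the aryl C–O bond is traced back to an aryl aldehyde. The bromine and both methoxy groups are thus bought in the correct positions, so no regiochemical question arises on ring B. The demand is that the alkene is introduced only after the peracid step.

## Other disconnections considered

**Alternative 1:** The cut is at C3–C4 and C4–C4a, with C4 supplied by carbon monoxide. In the forward sense the Z enol triflate A2 would react with zerovalent palladium (from Pd(OAc)2 and tricyclohexylphosphine), insert carbon monoxide (C3–C4), and the acylpalladium would acylate the ring A C–H bond ortho to the ether oxygen (C4–C4a), closing ring C to give A1.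
- In favour: ring A is bought with its oxygen pattern, and the aryloxy unit of A2 is symmetric, so both ortho C–H bonds are equivalent. On certainty of ring A regiochemistry this plan is the better one, since no folding selectivity is involved. It is the equal of the chosen plan in skeletal bonds made in the key step (two).
- Against: the prenyl ether cannot be present during a hot palladium-catalysed C–H acylation, which is why A1 carries a benzyl ether. Three operations follow the key step: hydrogenolysis, prenylation of the 4'-phenol and acid removal of two methoxymethyl ethers. The last exposes the new prenyl ether to conditions harsher than the brief pH 2–3 quench of the chosen plan.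
- Mechanism: the acylpalladium must find an electron-rich arene C–H bond faster than it is captured by other nucleophiles or decarbonylates. A2 must also be made as a single geometric isomer from an α-aryloxy ketone.
- Comparison: this plan closes one ring against two, needs four protecting-group events against none, and would run to roughly two or three steps more.

**Alternative 2:** The cut is at C3–C4 and O1–C8a. Acid chloride A4 would acylate the β-carbon of enamine A5. Aqueous K2CO3 in the same flask would hydrolyse the nitrogen function, and the enol oxygen would displace an ortho fluoride by addition–elimination, giving A3.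
- In favour: both partners are simple, no acid or transition metal touches the prenyl ether, and the two ortho fluorines are equivalent. In robustness and predictability of the key step itself this plan is the better one, and in regiochemical certainty it is at least the equal.
- Against: A3 is not at the target's substitution pattern. The C5–F and C7–F bonds must each become C–OH. Oxygen nucleophiles can also add at C2 and open ring C, the second substitution is slowed by the first oxygen substituent, and few hydroxide surrogates can be unmasked without acid or hydrogenolysis.
- Comparison: the chosen plan delivers both phenols free in the ring-forming step. This plan adds at least two chemoselectively uncertain steps after it, and A5 itself needs a homologation sequence from the ring B bromide.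

**Alternative 3:** The cut is at C4a–C5, C5–C6 and C7–C8, so that ring A is built on a preformed ring C. Irradiation of diazo ketone A7 would give, by Wolff rearrangement, a pyranonyl ketene that adds to siloxyalkyne A8 in a (2+2) sense. Warming would open the cyclobutenone (four-electron electrocyclic opening) and close the dienylketene (six-electron electrocyclisation) to A6, with the free hydroxyl at C5 and the silyl ether at C7.
- In favour: the position of each ring A oxygen is dictated by the pericyclic sequence, so in regiochemical certainty this plan is the better one. The conditions are neutral, so in mildness toward the prenyl ether and C2 it is the equal of the chosen plan. The two ring A oxygens emerge differentiated, which this target does not need.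
- Against: A7 needs a long preparation from kojic acid A9 (sulfonylation, cross-coupling with ring B, oxidation of the hydroxymethyl group, activation, diazomethane), and A8 is not a catalogue reagent. The 4-pyranone is itself photoactive, and the C4a=C8a bond that must enter the six-electron closure belongs to a cross-conjugated vinylogous ester.
- Comparison: three skeletal bonds are made in the key step against two, but one desilylation follows, the count would be several steps higher, and a hazardous reagent is needed.

Key step: step 9

## Route

Ar = 2,5-dimethoxy-4-(3-methylbut-2-enyloxy)phenyl.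

Remark: C9 is carried as its E methyl enol ether (same carbon skeleton and oxidation level as a dimethyl acetal, one methanol less). Its geometry is immaterial because the C8=C9 bond is re-formed by addition–elimination in step 9. Compounds 1, 4, 6, 13 and 14 are taken as catalogue chemicals.

Step 1
Reactants: 1 4-bromo-2,5-dimethoxybenzaldehyde
Product: 3 4-bromo-2,5-dimethoxyphenol, via 4-bromo-2,5-dimethoxyphenyl formate 2 (not isolated)
Conditions: mCPBA, CH2Cl2, 0 °C → rt; then K2CO3 (cat.), MeOH, rt
Reagents that add atoms: meta-chloroperoxybenzoic acid (mCPBA), OOC(=O)c1cccc(Cl)c1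
Why: Baeyer–Villiger oxidation in its Dakin form: the electron-rich aryl group migrates in the Criegee adduct to give formate 2, which base-catalysed methanolysis cleaves to phenol 3; the peracid is used before any alkene is present.

Step 2
Reactants: 3 4-bromo-2,5-dimethoxyphenol; 4 prenyl bromide (1-bromo-3-methylbut-2-ene)
Product: 5 1-bromo-2,5-dimethoxy-4-(3-methylbut-2-enyloxy)benzene
Conditions: K2CO3, acetone, reflux
Reagents that add atoms: none
Why: Williamson ether synthesis: the potassium phenoxide attacks the primary allylic bromide at oxygen by SN2, and carbonate in acetone favours O- over C-alkylation.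

Step 3
Reactants: 6 methyl (E)-3-methoxyprop-2-enoate
Product: 8 methyl (Z)-2-iodo-3-methoxyprop-2-enoate, via acetoxy iodo adduct 7 (not isolated)
Conditions: N-iodosuccinimide, AcOH, CH2Cl2, rt; then Et3N, rt
Reagents that add atoms: N-iodosuccinimide, O=C1CCC(=O)N1I
Why: Iodoacetoxylation of the enol ether (iodine to the α-carbon, acetate to the oxocarbenium carbon) followed by amine-induced elimination of acetic acid, the established α-iodination of a β-alkoxyacrylate; it should give the Z iodide with iodine and methoxy cis.

Step 4
Reactants: 5 1-bromo-2,5-dimethoxy-4-(3-methylbut-2-enyloxy)benzene; 8 methyl (Z)-2-iodo-3-methoxyprop-2-enoate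
Product: 11 methyl (E)-2-Ar-3-methoxyprop-2-enoate, via aryllithium 9 (not isolated), via arylzinc chloride 10 (not isolated)
Conditions: n-BuLi, THF, −78 °C; ZnCl2, −78 °C → rt; 8, Pd(PPh3)4 (5 mol %), THF, rt → 45 °C
Reagents that add atoms: none
Why: Bromine–lithium exchange, transmetalation to zinc and Negishi cross-coupling: zerovalent palladium inserts into the alkenyl C–I bond at room temperature with retention, so the Z iodide should give the E aryl acrylate; the arylzinc tolerates the ester, and at this temperature the allylic aryl ether should not be ionised.

Step 5
Reactants: 11 methyl (E)-2-Ar-3-methoxyprop-2-enoate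
Product: 12 (E)-2-Ar-3-methoxyprop-2-enoic acid
Conditions: LiOH·H2O, THF/MeOH/H2O, 50 °C; then 1 M HCl to pH 3, 0 °C
Reagents that add atoms: lithium hydroxide, [Li+].[OH-]
Why: Saponification by acyl–oxygen cleavage; the donor-substituted ester needs warming, both ethers are inert to hydroxide, and brief cold acidification to pH 3 should not hydrolyse the push–pull enol ether.

Step 6
Reactants: 13 2,2,6-trimethyl-4H-1,3-dioxin-4-one; 14 acetyl chloride
Product: 15 2,2-dimethyl-6-(2-oxopropyl)-4H-1,3-dioxin-4-one
Conditions: 13 (2 equiv), LiN(SiMe3)2 (2 equiv), THF, −78 °C; 14 (1 equiv), −78 °C; aq. NH4Cl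
Reagents that add atoms: none
Why: Vinylogous deprotonation gives the lithium dienolate of 13, which is C-acylated at its γ-carbon (vinylogous Claisen acylation); the second equivalent of dienolate deprotonates the more acidic product and so prevents double acylation.

Step 7
Reactants: 12 (E)-2-Ar-3-methoxyprop-2-enoic acid; 15 2,2-dimethyl-6-(2-oxopropyl)-4H-1,3-dioxin-4-one
Product: 17 6-[(5E)-5-Ar-6-methoxy-2,4-dioxohex-5-en-1-yl]-2,2-dimethyl-4H-1,3-dioxin-4-one, via acyl imidazolide 16 (not isolated)
Conditions: 12, 1,1'-carbonyldiimidazole, THF, rt; separately 15 (3 equiv), LiN(iPr)2 (6 equiv), THF, −78 °C; add 16, −78 → −40 °C; aq. NH4Cl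
Reagents that add atoms: none
Why: Claisen-type C-acylation of a ketone dianion by an acyl imidazole: the terminal, more basic carbanion of the dilithium salt of 15 attacks the acyl carbon of 16, which cannot be enolised because C8 bears no hydrogen; excess dianion absorbs the liberated imidazole and the acidic product, and the acyl carbon is more electrophilic than the donor-substituted C9.

Step 8
Reactants: 17 6-[(5E)-5-Ar-6-methoxy-2,4-dioxohex-5-en-1-yl]-2,2-dimethyl-4H-1,3-dioxin-4-one
Product: 19 methyl (8E)-8-Ar-9-methoxy-3,5,7-trioxonon-8-enoate, via acylketene 18 (not isolated)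
Conditions: MeOH (10 equiv), toluene, 110 °C (sealed), 45 min; evaporate, use crude at once
Reagents that add atoms: methanol, CO
Why: Thermal retro-(4+2) fragmentation of the dioxinone expels acetone and gives acylketene 18, which methanol traps as the β-keto ester; the medium is neutral and the temperature is well below that of an aromatic Claisen rearrangement of the prenyl ether.

Step 9
Reactants: 19 methyl (8E)-8-Ar-9-methoxy-3,5,7-trioxonon-8-enoate
Product: 21 brandisianin A, via acylphloroglucinol 20 (not isolated)
Conditions: Mg(OMe)2 (5 equiv), anhydrous MeOH, rt → 45 °C, Ar; then 1 M HCl to pH 2–3, 0 °C → rt, 30 min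
Reagents that add atoms: none
Why: Mg(OMe)2 turns 19 into a chelated polyenolate in which the C3, C5 and C7 carbonyls are enolised and metal-bound, so the C1 methyl ester is the only acyl electrophile left; the doubly activated C6 carbanion (future C4a) attacks C1 (future C8a) in a 6-exo-trig acyl substitution, and loss of methoxide with enolisation gives the aromatic acylphloroglucinol 20. The closest known reaction type is the base-mediated Claisen-mode cyclisation of 3,5,7-triketo esters to acylphloroglucinols, the laboratory copy of the chalcone synthase fold. The selectivity needed is this fold against the aldol fold (C2 onto C7) and against closure of the C5 enol oxygen on C9: C7 is a vinylogous ester carbonyl, α-branched and shielded by the ortho-methoxy aryl group, so it is a poor aldol acceptor, while the O5–Mg–O7 chelate holds O5 away from C9 and a pyranone formed that way should be reopened by methoxide, whereas aromatisation to 20 is irreversible. Ring C then closes when a C8a phenol(ate) of 20 adds to C9 of the β-methoxy enone (6-endo-trig oxa-Michael addition) and methanol is eliminated, the standard closure of a 2-hydroxyaryl β-alkoxyvinyl ketone to a chromone; the dilute acid completes the closure and protonates the phenoxides. The two ortho hydroxyls of 20 are equivalent by symmetry, so there is no regiochemical choice, and the one not used becomes the C5 hydroxyl. No stereocentre is formed and the E geometry of C8=C9 is erased in the addition–elimination. The prenyl ether is inert to methoxide and to pH 2–3 at 0 °C to room temperature, and keeping the mixture anhydrous until the quench avoids hydrolytic loss of C9 as formate.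

## Compound list

1 | 4-bromo-2,5-dimethoxybenzaldehyde | COc1cc(C=O)c(OC)cc1Br | starting material
2 | 4-bromo-2,5-dimethoxyphenyl formate | COc1cc(OC=O)c(OC)cc1Br | intermediate (not isolated)
3 | 4-bromo-2,5-dimethoxyphenol | COc1cc(O)c(OC)cc1Br | intermediate
4 | prenyl bromide (1-bromo-3-methylbut-2-ene) | CC(C)=CCBr | starting material
5 | 1-bromo-2,5-dimethoxy-4-(3-methylbut-2-enyloxy)benzene | COc1cc(OCC=C(C)C)c(OC)cc1Br | intermediate
6 | methyl (E)-3-methoxyprop-2-enoate | CO/C=C/C(=O)OC | starting material
7 | methyl 3-acetoxy-2-iodo-3-methoxypropanoate (racemic, mixture of diastereomers) | COC(OC(C)=O)C(I)C(=O)OC | intermediate (not isolated)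
8 | methyl (Z)-2-iodo-3-methoxyprop-2-enoate | CO/C=C(\I)C(=O)OC | intermediate
9 | [2,5-dimethoxy-4-(3-methylbut-2-enyloxy)phenyl]lithium | [Li]c1cc(OC)c(OCC=C(C)C)cc1OC | intermediate (not isolated)
10 | [2,5-dimethoxy-4-(3-methylbut-2-enyloxy)phenyl]zinc chloride | Cl[Zn]c1cc(OC)c(OCC=C(C)C)cc1OC | intermediate (not isolated)
11 | methyl (E)-2-[2,5-dimethoxy-4-(3-methylbut-2-enyloxy)phenyl]-3-methoxyprop-2-enoate | CO/C=C(/C(=O)OC)c1cc(OC)c(OCC=C(C)C)cc1OC | intermediate
12 | (E)-2-[2,5-dimethoxy-4-(3-methylbut-2-enyloxy)phenyl]-3-methoxyprop-2-enoic acid | CO/C=C(/C(O)=O)c1cc(OC)c(OCC=C(C)C)cc1OC | intermediate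
13 | 2,2,6-trimethyl-4H-1,3-dioxin-4-one | CC1=CC(=O)OC(C)(C)O1 | starting material
14 | acetyl chloride | CC(Cl)=O | starting material
15 | 2,2-dimethyl-6-(2-oxopropyl)-4H-1,3-dioxin-4-one | CC(=O)CC1=CC(=O)OC(C)(C)O1 | intermediate
16 | (E)-2-[2,5-dimethoxy-4-(3-methylbut-2-enyloxy)phenyl]-1-(1H-imidazol-1-yl)-3-methoxyprop-2-en-1-one | CO/C=C(/C(=O)n1ccnc1)c1cc(OC)c(OCC=C(C)C)cc1OC | intermediate (not isolated)
17 | 6-[(5E)-5-[2,5-dimethoxy-4-(3-methylbut-2-enyloxy)phenyl]-6-methoxy-2,4-dioxohex-5-en-1-yl]-2,2-dimethyl-4H-1,3-dioxin-4-one | CO/C=C(/C(=O)CC(=O)CC1=CC(=O)OC(C)(C)O1)c1cc(OC)c(OCC=C(C)C)cc1OC | intermediate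
18 | (8E)-8-[2,5-dimethoxy-4-(3-methylbut-2-enyloxy)phenyl]-9-methoxy-3,5,7-trioxonona-1,8-dien-1-one (acylketene) | CO/C=C(/C(=O)CC(=O)CC(=O)C=C=O)c1cc(OC)c(OCC=C(C)C)cc1OC | intermediate (not isolated)
19 | methyl (8E)-8-[2,5-dimethoxy-4-(3-methylbut-2-enyloxy)phenyl]-9-methoxy-3,5,7-trioxonon-8-enoate | CO/C=C(/C(=O)CC(=O)CC(=O)CC(=O)OC)c1cc(OC)c(OCC=C(C)C)cc1OC | intermediate (key-step precursor)
20 | (E)-2-[2,5-dimethoxy-4-(3-methylbut-2-enyloxy)phenyl]-3-methoxy-1-(2,4,6-trihydroxyphenyl)prop-2-en-1-one | CO/C=C(/C(=O)c1c(O)cc(O)cc1O)c1cc(OC)c(OCC=C(C)C)cc1OC | intermediate (not isolated)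
21 | brandisianin A, 5,7-dihydroxy-3-[2,5-dimethoxy-4-(3-methylbut-2-enyloxy)phenyl]-4H-chromen-4-one | COc1cc(-c2coc3cc(O)cc(O)c3c2=O)c(OC)cc1OCC=C(C)C | target

## Step count and least certain steps

Total: 9 steps. Longest linear sequence: 7 steps (steps 1, 2, 4, 5, 7, 8, 9). Steps 3 and 6 are on side branches.

**Step 9 (key step).**
- Most likely failure: folding of the chain in the wrong mode. This could be aldol closure of C2 on C7, or closure of the C5 enol oxygen on C9 if the Claisen fold is slow and acid is added too early.
- Also possible: hydrolytic excision of C9 during the quench, and ionisation of the prenyl ether if the acid is too strong or too prolonged.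
- Why: the polyenolate has several nucleophilic and electrophilic sites, and the outcome depends on chelation.
- Fallback, from 16 (made from 12 as in step 7) to 21, with ring A bought instead of folded: phloroglucinol is etherified with 2-(trimethylsilyl)ethoxymethyl chloride and iPr2NEt to 1,3,5-tris{[2-(trimethylsilyl)ethoxy]methoxy}benzene F1. F1 is lithiated between two acetal oxygens (n-BuLi, THF, 0 °C) and the aryllithium is acylated by 16 at −78 °C to the ketone (E)-2-Ar-3-methoxy-1-(2,4,6-tris{[2-(trimethylsilyl)ethoxy]methoxy}phenyl)prop-2-en-1-one F2. Bu4NF in THF/DMPU at 60 °C removes the three groups, and the ortho phenoxide set free closes ring C on C9 as in step 9, which should give 21 after a neutral work-up.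

**Step 7.**
- Most likely failure: proton transfer from liberated imidazole or from the product to the dianion, conjugate addition–elimination of the dianion at C9 in place of acyl substitution, or O-acylation.
- Why: the electrophile is a hindered, donor-substituted acyl imidazole that is also a vinylogous ester.
- Fallback, from 11 to 17, with an aldehyde as electrophile: iBu2AlH (CH2Cl2, −78 °C) reduces 11 to (E)-2-Ar-3-methoxyprop-2-en-1-ol F3. MnO2 oxidises F3 to (E)-2-Ar-3-methoxyprop-2-enal F4. The dilithium salt of 15 adds to the aldehyde carbonyl of F4 (aldol addition, −78 °C) to give racemic 6-[(5E)-5-Ar-4-hydroxy-6-methoxy-2-oxohex-5-en-1-yl]-2,2-dimethyl-4H-1,3-dioxin-4-one F5. Dess–Martin periodinane buffered with NaHCO3 oxidises F5 to 17.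

**Step 8.**
- Most likely failure: premature cyclisation during heating. This could be capture of the ketene by an internal enol oxygen, aldol aromatisation, or conjugate closure on C9.
- Why: the unmasked chain is reactive at 110 °C.
- Fallback, from 12 (activated as 16) to 19 without passing through 17: commercial methyl 3,5-dioxohexanoate is converted into its trilithium salt (LiN(iPr)2, 3 equiv, THF, 0 °C) and acylated at the terminal C6 carbanion by 16 at −78 °C. The triketo ester 19 is then formed cold, with no dioxinone and no thermolysis. This way makes no compound outside the list (F0).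

**Step 4.**
- Most likely failure: slow coupling of two hindered partners, leading to protonation or homocoupling of the arylzinc, or ionisation of the allylic ether by zerovalent palladium if the mixture has to be heated.
- Fallback, from 5 (through 9) to 11, with no palladium: aryllithium 9 is added to excess dimethyl oxalate at −78 °C to give methyl 2-Ar-2-oxoacetate F6. Wittig olefination with methoxymethylenetriphenylphosphorane (from (methoxymethyl)triphenylphosphonium chloride and KOtBu, THF, 0 °C) gives 11 together with methyl (Z)-2-Ar-3-methoxyprop-2-enoate F7, which is removed by chromatography.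

## Further compounds

F1 | step 9 | 1,3,5-tris{[2-(trimethylsilyl)ethoxy]methoxy}benzene | C[Si](C)(C)CCOCOc1cc(OCOCC[Si](C)(C)C)cc(OCOCC[Si](C)(C)C)c1
F2 | step 9 | (E)-2-[2,5-dimethoxy-4-(3-methylbut-2-enyloxy)phenyl]-3-methoxy-1-(2,4,6-tris{[2-(trimethylsilyl)ethoxy]methoxy}phenyl)prop-2-en-1-one | CO/C=C(/C(=O)c1c(OCOCC[Si](C)(C)C)cc(OCOCC[Si](C)(C)C)cc1OCOCC[Si](C)(C)C)c1cc(OC)c(OCC=C(C)C)cc1OC
F3 | step 7 | (E)-2-[2,5-dimethoxy-4-(3-methylbut-2-enyloxy)phenyl]-3-methoxyprop-2-en-1-ol | CO/C=C(/CO)c1cc(OC)c(OCC=C(C)C)cc1OC
F4 | step 7 | (E)-2-[2,5-dimethoxy-4-(3-methylbut-2-enyloxy)phenyl]-3-methoxyprop-2-enal | CO/C=C(/C=O)c1cc(OC)c(OCC=C(C)C)cc1OC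
F5 | step 7 | 6-[(5E)-5-[2,5-dimethoxy-4-(3-methylbut-2-enyloxy)phenyl]-4-hydroxy-6-methoxy-2-oxohex-5-en-1-yl]-2,2-dimethyl-4H-1,3-dioxin-4-one (racemic) | CO/C=C(/C(O)CC(=O)CC1=CC(=O)OC(C)(C)O1)c1cc(OC)c(OCC=C(C)C)cc1OC
F0 | step 8 | none | none
F6 | step 4 | methyl 2-[2,5-dimethoxy-4-(3-methylbut-2-enyloxy)phenyl]-2-oxoacetate | COC(=O)C(=O)c1cc(OC)c(OCC=C(C)C)cc1OC
F7 | step 4 | methyl (Z)-2-[2,5-dimethoxy-4-(3-methylbut-2-enyloxy)phenyl]-3-methoxyprop-2-enoate | CO/C=C(\C(=O)OC)c1cc(OC)c(OCC=C(C)C)cc1OC
A1 | alternative 1 | 3-[4-(benzyloxy)-2,5-dimethoxyphenyl]-5,7-bis(methoxymethoxy)-4H-chromen-4-one | COCOc1cc(OCOC)c2c(c1)occ(-c1cc(OC)c(OCc3ccccc3)cc1OC)c2=O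
A2 | alternative 1 | (Z)-1-[4-(benzyloxy)-2,5-dimethoxyphenyl]-2-[3,5-bis(methoxymethoxy)phenoxy]ethenyl trifluoromethanesulfonate | COCOc1cc(OCOC)cc(O/C=C(\OS(=O)(=O)C(F)(F)F)c2cc(OC)c(OCc3ccccc3)cc2OC)c1
A3 | alternative 2 | 5,7-difluoro-3-[2,5-dimethoxy-4-(3-methylbut-2-enyloxy)phenyl]-4H-chromen-4-one | COc1cc(-c2coc3cc(F)cc(F)c3c2=O)c(OC)cc1OCC=C(C)C
A4 | alternative 2 | 2,4,6-trifluorobenzoyl chloride | O=C(Cl)c1c(F)cc(F)cc1F
A5 | alternative 2 | 4-{(E)-2-[2,5-dimethoxy-4-(3-methylbut-2-enyloxy)phenyl]ethenyl}morpholine | COc1cc(/C=C/N2CCOCC2)c(OC)cc1OCC=C(C)C
A6 | alternative 3 | 5-hydroxy-7-(triisopropylsilyloxy)-3-[2,5-dimethoxy-4-(3-methylbut-2-enyloxy)phenyl]-4H-chromen-4-one | COc1cc(-c2coc3cc(O[Si](C(C)C)(C(C)C)C(C)C)cc(O)c3c2=O)c(OC)cc1OCC=C(C)C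
A7 | alternative 3 | 2-diazo-1-{5-[2,5-dimethoxy-4-(3-methylbut-2-enyloxy)phenyl]-4-oxo-4H-pyran-2-yl}ethan-1-one | COc1cc(-c2coc(C(=O)C=[N+]=[N-])cc2=O)c(OC)cc1OCC=C(C)C
A8 | alternative 3 | (ethynyloxy)triisopropylsilane | C#CO[Si](C(C)C)(C(C)C)C(C)C
A9 | alternative 3 | kojic acid, 5-hydroxy-2-(hydroxymethyl)-4H-pyran-4-one | O=c1cc(CO)occ1O
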